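**Numbering used throughout:** 1 pent-1-yne; 2 1-iodopent-1-yne; 3 acetic acid; 4 (Z)-1-iodopent-1-en-2-yl acetate; 5 carbon monoxide; 6 ethynyltrimethylsilane; 7 silyl ynone; 8 bromo ynone; 9 free bromoalkynyl diketone; 10 6-bromopyranone; 11 3,6-dibromopyranone; 12 3,5,6-tribromopyranone; 13 C1' monobromide; 14 target.

## Analysis of the target

The target 14 is a monocyclic 4H-pyran-4-one in which every ring carbon is substituted. With the ring numbered O1, C2, C3, C4 (carbonyl), C5, C6, C2 carries a 1,1-dibromopropyl chain (C1' = CBr2, C2' = CH2, C3' = CH3), and C3, C5 and C6 each carry bromine. There is no stereocentre, since C1' holds two identical bromines; the only stereochemical element on the way is a double-bond geometry in an open-chain intermediate. The five bromines sit in three electronically different places: C3 and C5 are the nucleophilic α-carbons of a vinylogous ester and accept electrophilic bromine, C6 is the electrophilic β-carbon next to O1, which electrophilic substitution does not reach, and C1' is an allylic-type side-chain position. The sensitive groups are the C6–Br bond (a vinylogous acyl bromide that oxygen and nitrogen nucleophiles displace by addition–elimination), the ring itself (opened at C2/C6 by strong nucleophiles) and the tertiary gem-dibromide at C1', which can lose HBr towards C2'. The difficulty is therefore to place a bromine at C6 by something other than electrophilic substitution and to make the gem-dibromide late enough that it is not lost again. The strategy rests on C4: it is bonded only to C3 and C5 and carries only oxygen, so it can be carbon monoxide placed between a C2–C3 vinyl unit that already holds O1 and a C5–C6 alkyne whose terminal carbon becomes C6 and can be brominated before the ring exists.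

## Retrosynthetic reasoning

**14 to 12 (two C1'–Br bonds).** The gem-dibromide is the group most prone to elimination, so it is made last and never carried through acid, base or metal catalysis. In 12 every ring carbon is blocked and C1' is the only C–H position whose radical is conjugated with the ring. A radical chain bromination therefore has one activated site and has to run twice at it, passing through 13.

**12 to 10 (C3–Br and C5–Br).** These carbons are the α-positions of the vinylogous ester and the natural sites of electrophilic substitution, so both halogens can be introduced in one operation on 10, through 11. The C6–Br bond is deliberately not cut here, because no electrophilic halogenation reaches C6.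

**10 to 8 (O1–C6, ring opening).** Cutting here turns C6 into the terminal carbon of a bromoalkyne conjugated to the C4 ketone, and O1 into an enol oxygen at C2, masked as the acetate in 8. The forward reaction must remove the acetyl group and let the enol oxygen of 9 add to the bromine-bearing alkyne carbon in the 6-endo sense, without another nucleophile taking that carbon. For that reason the unmasking is planned under acid catalysis and not with an alkoxide base. The gain is that the C6 bromine arrives as part of the chain.

**8 to 7 (alkyne C–Br traced to C–Si).** A silyl cap is needed in the preceding coupling, where a free terminus could couple twice and a bromoalkyne would itself undergo oxidative addition. Exchange of silicon for bromine on an alkyne is a mild, neutral operation that the enol acetate should tolerate.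

**7 to 4 + 5 + 6 (C3–C4 and C4–C5).** Both bonds to C4 are cut at once. This gives the vinyl iodide 4 (C2, C3, O1 and the side chain), carbon monoxide 5 (C4) and the alkyne 6 (C5, C6). The cut is made here because C4 carries nothing but oxygen and joins an sp2 to an sp carbon, which is the pattern that migratory insertion of 5 into a vinyl–palladium bond followed by alkynyl transfer produces. A cut at C2–C3 or C5–C6 would require a pre-formed acylating agent or acetylenic ketone. The gain is convergence: all eight skeletal carbons come from three small molecules and two C–C bonds form in one step. The forward reaction must insert 5 before the alkynyl group is transferred and must keep the double-bond geometry.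

**4 to 2 + 3 (C2–O1).** The enol acetate is traced to the iodoalkyne 2 and acetic acid 3. The forward reaction must add the O–H bond across the triple bond with oxygen at the internal carbon and in the anti sense, so that iodine and acetate end up cis.

**2 to 1 (C–I).** The C–I bond is cut to the terminal alkyne 1, which supplies C2, C3 and the whole side chain.

## Alternatives that were turned down

**Alternative 1:** The ring would be cut at C2–C3 and O1–C6 and formed by a hetero-Diels–Alder reaction of the aldehyde 2,2-dibromobutanal A2 with the oxygenated diene (E)-1-methoxy-3-(trimethylsilyloxy)buta-1,3-diene A3 under a zinc Lewis acid. Acidic work-up would strip the methoxy and silyl groups of the cycloadduct and leave racemic 2-(1,1-dibromopropyl)-2,3-dihydro-4H-pyran-4-one A1.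
- For: ring and complete side chain, gem-dibromide included, appear in one convergent step, and the diene A3 needs no preparation. On this point the alternative is stronger than the chosen route, which needs a double radical bromination at C1' at the very end.
- Against: A1 is at the wrong oxidation level. It must be dehydrogenated across C2–C3 next to a carbon holding two bromines and an adjacent methylene, an arrangement primed for elimination. The C2 stereocentre is made only to be destroyed. Neither A2 nor A3 brings a ring bromine, so none of the three is in place, and the one at C6 cannot be introduced by electrophilic substitution. A2 is a hindered, easily hydrated aldehyde.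
- Comparison: the labile gem-dibromide of A1 would travel through four or more further steps. The chosen strategy gives up the early side-chain halogenation and gets in return the pyranone oxidation level directly and a C6 bromine that comes with the alkyne.

**Alternative 2:** Only O1–C6 is cut. The open-chain precursor 1,1,2-tribromooct-1-ene-3,5-dione A5 would close under mild carbonate base by addition of the enol oxygen to the dibrominated alkene carbon and loss of bromide. The product is 2,3-dibromo-6-propyl-4H-pyran-4-one A4, which in target numbering is the 5,6-dibromo-2-propyl compound.
- For: the closure is a simple vinylic substitution, and A4 would already hold the C5 and C6 bromines, so only C3 and C1' remain. In step count after the key step and in the handling of C5 the alternative is stronger than the chosen route, which must brominate C5 in a ring already deactivated by the C6 bromine.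
- Against: the difficulty moves into the preparation of A5. A tribromoacryloyl unit would have to acylate a methyl ketone enolate, yet it is at least as reactive at its dibromovinyl carbon and at bromine as at the carbonyl, and the β-diketone formed is a further nucleophile for the same unit.
- Comparison: the step from A5 to A4 would be safe, but A5 is not reached by reliable chemistry. The chosen route forms the same O1–C6 bond by a related closure and builds the chain by catalytic C–C bond formation from stable components, so the risk sits in one well-precedented coupling.

**Alternative 3:** The six-membered ring would arise from a five-membered one. Dibromocarbene A8, generated from a haloform and an alkoxide base, would add to the oxygenated C2=C3 double bond of 2-propyl-3-(triisopropylsilyloxy)furan A7. Opening of the dibromocyclopropane with loss of bromide and silyl would insert one carbon and give 3-bromo-2-propyl-4H-pyran-4-one A6.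
- For: A6 carries the C3 bromine from the moment the ring forms, one bromination fewer than in the chosen route at that position, and the expansion is short.
- Against: A7 is an electron-rich, acid-sensitive silyl enol ether that itself takes several steps to make. A8 can also attack the other furan double bond. The bromine that A6 gains, at C3, is the easiest of the three to introduce anyway, while C6 of A6 is again an unsubstituted electrophilic position with no direct bromination.
- Comparison: the chosen route spends one ordinary electrophilic bromination on C3 and in exchange solves C6, the position that decides whether the target can be reached; A6 leaves that problem open.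

Key step: step 3

**Remark on the chemistry:** ring positions are quoted in the numbering of the target (side chain at C2); the systematic names of 10 and 12–14 number the ring from the other end. The acetate is removed under acid and not with carbonate in methanol, because an alkoxide would compete for the bromine-bearing carbon and displace the C6 bromide.

## Route

Step 1
Reactants: 1 pent-1-yne
Product: 2 1-iodopent-1-yne
Conditions: NIS, AgNO3 (cat.), acetone, rt, dark
Reagents that add atoms: N-iodosuccinimide, O=C1CCC(=O)N1I
Why: Silver-catalysed electrophilic iodination of a terminal alkyne; the silver acetylide formed from 1 is iodinated by NIS, and 1 has no other reactive site.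

Step 2
Reactants: 2 1-iodopent-1-yne; 3 acetic acid
Product: 4 (Z)-1-iodopent-1-en-2-yl acetate
Conditions: Ph3PAuNTf2 (2 mol %), toluene, rt
Reagents that add atoms: none
Why: Gold-catalysed hydroacyloxylation of a haloalkyne; acetic acid attacks the gold–alkyne complex anti to the metal at the carbon remote from iodine, and protodeauration places H trans to the acetate, so iodine and acetate end up cis (Z). This fixes O1 on C2 next to the C3 iodide.

Step 3
Reactants: 4 (Z)-1-iodopent-1-en-2-yl acetate; 5 carbon monoxide; 6 ethynyltrimethylsilane
Product: 7 (Z)-3-oxo-1-(trimethylsilyl)oct-4-en-1-yn-5-yl acetate
Conditions: PdCl2(PPh3)2 (5 mol %), CuI (2 mol %), Et3N (2 equiv), THF, CO (1–3 bar), rt, slow addition of 6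
Reagents that add atoms: none
Why: The divalent palladium precatalyst is reduced in the flask to zerovalent palladium, which inserts into the vinyl C–I bond of 4 with retention; 5 then inserts to give an acylpalladium species (C3–C4 bond), the copper acetylide formed from 6, CuI and Et3N transmetalates, and reductive elimination forms the C4–C5 bond and releases 7, while Et3N takes up HI. The closest known reaction type is the carbonylative Sonogashira coupling of aryl and vinyl iodides with silylacetylenes, whose aromatic counterpart is the assembly of flavones from 2-iodophenols, carbon monoxide and terminal alkynes. No ring closes and no stereocentre forms; the only stereochemical demand is retention of the Z geometry, which oxidative addition and insertion both respect. The selectivity needed is carbonylative over direct coupling, which a CO-saturated solution, the electron-rich oxygen-substituted vinylpalladium (fast CO insertion), a low CuI loading and slow addition of 6 should secure. The silyl cap prevents a second coupling at the alkyne terminus, and the acetate is inert to the tertiary amine. The Z geometry puts O1 cis to the new acyl group as ring closure requires, and a partial loss of geometry would still converge, because the enol forms interconvert once the acetate is removed.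

Step 4
Reactants: 7 (Z)-3-oxo-1-(trimethylsilyl)oct-4-en-1-yn-5-yl acetate
Product: 8 (Z)-1-bromo-3-oxooct-4-en-1-yn-5-yl acetate
Conditions: NBS, AgNO3 (cat.), acetone, rt, dark; aqueous work-up
Reagents that add atoms: N-bromosuccinimide, O=C1CCC(=O)N1Br
Why: Silver-mediated desilylative bromination of an alkynylsilane; the C(sp)–Si bond is exchanged for a silver acetylide that NBS brominates, while the push–pull enol acetate alkene is too electron-poor to compete under these neutral conditions. The future C6 bromine is thus on carbon before the ring exists.

Step 5
Reactants: 8 (Z)-1-bromo-3-oxooct-4-en-1-yn-5-yl acetate
Product: 10 2-bromo-6-propyl-4H-pyran-4-one, via 1-bromooct-1-yne-3,5-dione 9 (not isolated)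
Conditions: HBr (33% in AcOH, 0.2 equiv), MeOH–CH2Cl2 (1:4), 0 °C to rt
Reagents that add atoms: none
Why: Acid-catalysed transesterification passes the acetyl group to methanol and frees the 1,3-diketone 9, whose enol oxygen adds to the bromine-bearing alkyne carbon in a 6-endo-dig conjugate addition, the classical closure of acetylenic β-diketones to 4-pyranones. With HBr as catalyst the only anionic nucleophile is bromide, whose addition to the ynone and re-expulsion on closure lead to the same product, whereas an alkoxide would replace the C6 bromine.

Step 6
Reactants: 10 2-bromo-6-propyl-4H-pyran-4-one
Product: 12 2,3,5-tribromo-6-propyl-4H-pyran-4-one, via 3,6-dibromo-2-propyl-4H-pyran-4-one 11 (not isolated)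
Conditions: Br2 (2.5 equiv), AcOH, rt to 50 °C
Reagents that add atoms: bromine, BrBr
Why: Electrophilic bromination of the vinylogous ester; C3 and C5 (target numbering) are the α-carbons of the 4-pyranone and the only ring C–H positions left, the alkyl-flanked C3 should react first (11) and C5 should follow with excess bromine and gentle warming. The bromide released can only exchange degenerately at C6.

Step 7
Reactants: 12 2,3,5-tribromo-6-propyl-4H-pyran-4-one
Product: 14 2,3,5-tribromo-6-(1,1-dibromopropyl)-4H-pyran-4-one, via 2,3,5-tribromo-6-(1-bromopropyl)-4H-pyran-4-one 13 (not isolated)
Conditions: NBS (2.3 equiv), hν (visible lamp), PhCF3, 60 °C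
Reagents that add atoms: N-bromosuccinimide, O=C1CCC(=O)N1Br
Why: Wohl–Ziegler radical bromination; with the ring fully substituted, the C1' hydrogens are the only ones that give a radical conjugated with the pyranone, and the first bromine stabilises the second C1' radical, so two equivalents of NBS should give the gem-dibromide by way of 13. Light at moderate temperature and the absence of base should limit loss of HBr towards C2'.

## Compound list

1 | pent-1-yne | CCCC#C | starting material
2 | 1-iodopent-1-yne | CCCC#CI | intermediate
3 | acetic acid | CC(=O)O | starting material
4 | (Z)-1-iodopent-1-en-2-yl acetate | CCC/C(OC(C)=O)=C/I | intermediate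
5 | carbon monoxide | [C-]#[O+] | starting material
6 | ethynyltrimethylsilane | C#C[Si](C)(C)C | starting material
7 | (Z)-3-oxo-1-(trimethylsilyl)oct-4-en-1-yn-5-yl acetate | CCC/C(OC(C)=O)=C/C(=O)C#C[Si](C)(C)C | intermediate
8 | (Z)-1-bromo-3-oxooct-4-en-1-yn-5-yl acetate | CCC/C(OC(C)=O)=C/C(=O)C#CBr | intermediate
9 | 1-bromooct-1-yne-3,5-dione | CCCC(=O)CC(=O)C#CBr | intermediate (not isolated)
10 | 2-bromo-6-propyl-4H-pyran-4-one (target numbering: 6-bromo-2-propyl) | CCCc1cc(=O)cc(Br)o1 | intermediate
11 | 3,6-dibromo-2-propyl-4H-pyran-4-one | CCCc1oc(Br)cc(=O)c1Br | intermediate (not isolated)
12 | 2,3,5-tribromo-6-propyl-4H-pyran-4-one (target numbering: 3,5,6-tribromo-2-propyl) | CCCc1oc(Br)c(Br)c(=O)c1Br | intermediate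
13 | 2,3,5-tribromo-6-(1-bromopropyl)-4H-pyran-4-one (racemic) | CCC(Br)c1oc(Br)c(Br)c(=O)c1Br | intermediate (not isolated)
14 | 2,3,5-tribromo-6-(1,1-dibromopropyl)-4H-pyran-4-one (target numbering: 3,5,6-tribromo-2-(1,1-dibromopropyl)) | CCC(Br)(Br)c1oc(Br)c(Br)c(=O)c1Br | target

## Step count and least certain steps

Total step count: 7. Longest linear sequence: 7 steps, from 1 to 14; 3, 5 and 6 enter as single components.

**Step 3 (key step).** The most likely failure is direct coupling without carbonylation: the copper acetylide reaches the vinylpalladium iodide before 5 has inserted and a simple enyne results. A second possibility is loss of the cis acetate from the vinylpalladium species by β-elimination.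
Fallback, from 4 to 7: the two bonds to C4 are formed in separate steps, so direct coupling cannot occur. Palladium-catalysed formylation of 4 (Pd(PPh3)4, CO, Bu3SnH, THF, 50 °C) should give (Z)-1-oxohex-2-en-3-yl acetate F1. Addition of the bromomagnesium acetylide generated from 6 with EtMgBr, at −78 °C, where the aldehyde reacts far faster than the enol acetate, followed by a cold quench with AcOH so that the new alkoxide cannot take over the neighbouring acetyl group, should give racemic (Z)-3-hydroxy-1-(trimethylsilyl)oct-4-en-1-yn-5-yl acetate F2. Oxidation of this doubly activated alcohol with MnO2 in CH2Cl2 comes back to the route at 7.

**Step 5.** The most likely failure is conjugate addition of methanol to the bromine-bearing carbon before or after closure, followed by loss of bromide, so that C6 ends up with an alkoxy group. Slow acetyl transfer under acid is the second concern.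
Fallback, from 8 to 11: no oxygen nucleophile is used. Treating 8 with Br2 (1.1 equiv) in CH2Cl2 at 0 °C should brominate the enol acetate at the future C3 with expulsion of acetyl bromide. This gives racemic 1,4-dibromooct-1-yne-3,5-dione F3, whose enol closes in the 6-endo sense once a catalytic amount of HBr in AcOH is added. The route is rejoined at 11, which is then brominated at C5 under the conditions of step 6.

**Step 7.** The most likely failures are radical attack at C2' after the first bromination, which gives vicinal instead of geminal dibromination, and loss of HBr from the tertiary bromide towards C2'.
Fallback, from 12 to 14: an ionic sequence replaces the radical one. LiN(SiMe3)2 in THF at −78 °C should deprotonate C1', the only acidic C–H (vinylogous α-position). Bromination of the dienolate with 1,2-dibromo-1,1,2,2-tetrachloroethane gives 13, and a second, easier deprotonation and bromination gives 14. No compound outside the list is made.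

**Step 6.** The most likely failure is stalling of the second substitution at C5, because the C6 bromine and protonation by HBr deactivate the ring, with ionic bromination beginning at C1' instead.
Fallback, from 7 to 12: the ring is brominated before C6 carries bromine. K2CO3 in MeOH at rt should remove silyl and acetyl groups from 7 and close the ring to 2-propyl-4H-pyran-4-one F4. Br2 in AcOH then substitutes C3 and C5 of this undeactivated ring to give 3,5-dibromo-2-propyl-4H-pyran-4-one F5. Magnesiation of the remaining C6–H with TMPMgCl·LiCl in THF at −40 °C and quenching with 1,2-dibromo-1,1,2,2-tetrachloroethane installs the C6 bromine and returns to the route at 12.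

## Further compounds

F1 | step 3 | (Z)-1-oxohex-2-en-3-yl acetate | CCC/C(OC(C)=O)=C/C=O
F2 | step 3 | (Z)-3-hydroxy-1-(trimethylsilyl)oct-4-en-1-yn-5-yl acetate (racemic) | CCC/C(OC(C)=O)=C/C(O)C#C[Si](C)(C)C
F3 | step 5 | 1,4-dibromooct-1-yne-3,5-dione (racemic) | CCCC(=O)C(Br)C(=O)C#CBr
F4 | step 6 | 2-propyl-4H-pyran-4-one | CCCc1cc(=O)cco1
F5 | step 6 | 3,5-dibromo-2-propyl-4H-pyran-4-one | CCCc1occ(Br)c(=O)c1Br
F0 | step 7 | none | none
A1 | alternative 1 | 2-(1,1-dibromopropyl)-2,3-dihydro-4H-pyran-4-one (racemic) | CCC(Br)(Br)C1CC(=O)C=CO1
A2 | alternative 1 | 2,2-dibromobutanal | CCC(Br)(Br)C=O
A3 | alternative 1 | (E)-1-methoxy-3-(trimethylsilyloxy)buta-1,3-diene | CO/C=C/C(=C)O[Si](C)(C)C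
A4 | alternative 2 | 2,3-dibromo-6-propyl-4H-pyran-4-one | CCCc1cc(=O)c(Br)c(Br)o1
A5 | alternative 2 | 1,1,2-tribromooct-1-ene-3,5-dione | CCCC(=O)CC(=O)C(Br)=C(Br)Br
A6 | alternative 3 | 3-bromo-2-propyl-4H-pyran-4-one | CCCc1occc(=O)c1Br
A7 | alternative 3 | 2-propyl-3-(triisopropylsilyloxy)furan | CCCc1occc1O[Si](C(C)C)(C(C)C)C(C)C
A8 | alternative 3 | dibromocarbene | Br[C]Br
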